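**Assumption:** the lactol carbon C1 mutarotates, so its configuration is taken as thermodynamically controlled; the 1S anomer in the target SMILES is assumed to be the equilibrium (natural) form. Xenicane numbering is used in the comments (C1 lactol, O2, C3, C4, C4a, C5–C11, C11a; C9 bears OAc; C11 bears the methylidene).

## Retrosynthetic overview

1. The pyran lactol is made last: reduction of a temporary C9–O–C1(=O) lactone bridge releases C9–OH and the C1 aldehyde, which closes onto C3–OH; C9 is then acetylated.
2. The side chain comes from a cross-aldol condensation of a C4–CH2–CHO aldehyde with (E)-4-hydroxy-4-methylpent-2-enal; the C4=C12 geometry is the thermodynamic α-substituted enal geometry.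
3. The nine-membered ring is closed at C4a–C5 by conjugate addition of a primary alkyl radical to an (E)-α-alkylidene-β-methylidene δ-lactone. The lactone bridge relays the C9 configuration to C4a and C11a.
4. The dienyl lactone comes from Suzuki coupling of a 2-borylallyl carbinol with a (Z)-α-bromo enoate, then lactonisation; the carbinol comes from asymmetric 2-bromoallylation of an (E)-enal (sets C9).
5. Ring order: six-membered relay lactone → nine-membered carbocycle (radical step) → pyran lactol.

## Route

**Step 1**
Reactants: 1, but-3-yn-1-ol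
Product: 2, (2E)-3-methylpent-2-ene-1,5-diol
Conditions: Me3Al, Cp2ZrCl2 (cat.), CH2Cl2, 0 °C→rt; then n-BuLi, (CH2O)n, THF, −78 °C→rt
Reagents that add atoms: trimethylaluminium, C[Al](C)C (adds CH3); paraformaldehyde, C=O (adds CH2O)
Why: Negishi Zr-catalysed carboalumination adds Me–Al syn across the alkyne, and hydroxymethylation of the alkenyl alanate proceeds with retention, fixing the E-trisubstituted C7=C8 alkene.

**Step 2**
Reactants: 2
Product: 3, (2E)-5-hydroxy-3-methylpent-2-enal
Conditions: activated MnO2, CH2Cl2, rt
Reagents that add atoms: none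
Why: MnO2 oxidises only the allylic primary alcohol; the saturated primary alcohol and the alkene geometry are untouched.

**Step 3**
Reactants: 3
Product: 4, (2E)-5-bromo-3-methylpent-2-enal
Conditions: CBr4, PPh3, CH2Cl2, 0 °C
Reagents that add atoms: carbon tetrabromide, BrC(Br)(Br)Br (adds Br)
Why: Appel bromination of the only hydroxyl installs the radical precursor at C5; the enal is inert.

**Step 4**
Reactants: 4; 5, 2,3-dibromoprop-1-ene
Product: 6, (4R,5E)-2,8-dibromo-6-methylocta-1,5-dien-4-ol
Conditions: CrCl2 (cat.), Kishi chiral sulfonamide ligand, Mn, TMSCl, 2,6-lutidine, LiCl, MeCN/THF, 0 °C; then dilute HCl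
Reagents that add atoms: none (5 is a reactant)
Why: Catalytic asymmetric Cr-mediated (Nozaki–Hiyama–Kishi-type) 2-bromoallylation adds 1,2 to the enal with ligand-controlled facial selectivity, setting C9 as R; without Ni or Co the vinyl and alkyl bromides do not react.

**Step 5**
Reactants: 7, 3,3-dimethoxypropanal
Product: 8, ethyl (2Z)-2-bromo-5,5-dimethoxypent-2-enoate
Conditions: Ph3P=C(Br)CO2Et, CH2Cl2, rt
Reagents that add atoms: ethyl bromo(triphenylphosphoranylidene)acetate, CCOC(=O)C(Br)=P(c1ccccc1)(c1ccccc1)c1ccccc1 (adds C(Br)CO2Et)
Why: Wittig olefination with the stabilised α-bromo ylide places the alkyl chain trans to the ester, giving the (Z)-α-bromo enoate whose geometry is transferred in Step 6.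

**Step 6**
Reactants: 6; 8
Product: 9, ethyl (2E)-2-[(4R,5E)-8-bromo-4-hydroxy-6-methylocta-1,5-dien-2-yl]-5,5-dimethoxypent-2-enoate
Conditions: 6, B2pin2, Pd(dppf)Cl2 (cat.), KOAc, dioxane, 80 °C; then 8, aq. K3PO4, 50 °C (one pot)
Reagents that add atoms: none (boron is lost)
Why: Miyaura borylation of the 2-bromo-1-alkene followed by Suzuki–Miyaura coupling proceeds with retention at the bromo-enoate, so the C4 arm ends trans to the ester (E); the primary alkyl bromide does not undergo oxidative addition with this catalyst.

**Step 7**
Reactants: 9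
Product: 10, (3E,6R)-6-[(1E)-4-bromo-2-methylbut-1-en-1-yl]-3-(3,3-dimethoxypropylidene)-4-methylideneoxan-2-one
Conditions: CSA (10 mol %), PhMe, 5 Å MS, 50 °C; product used at once
Reagents that add atoms: none
Why: Acid-catalysed 6-exo lactonisation of the δ-hydroxy ester ties C9–O to C1 without touching the alkylidene geometry or the C9 centre.

**Step 8**
Reactants: 10
Product: 11, (1R,2R,5E,7R)-2-(2,2-dimethoxyethyl)-5-methyl-10-methylidene-8-oxabicyclo[5.2.2]undec-5-en-9-one
Conditions: Bu3SnH (1.3 equiv) and AIBN added by syringe pump over 12 h to 10 (2 mM) in PhH, 80 °C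
Reagents that add atoms: none
Why: Proposed new method: a tin-hydride Giese-type ring closure in which the primary C5 radical adds to the exocyclic β-carbon (C4a) of the alkylidene lactone to form a bridged nine-membered ring; the closest known reactions are endo-mode radical macrocyclisations onto enoates and 8-endo cyclisations onto activated alkenes. The stereochemical and regiochemical reasoning:
- The chain on C9 can reach C4a only across its own face of the lactone, so with the fixed (E)-alkylidene geometry the C4 arm ends anti to the lactone bridge (correct C4a).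
- The resulting bridgehead radical at C11a can only take H from the exo face (correct C11a).
- Attack at the other diene terminus would give an (E)-cyclooctene, and H-transfer to the methylidene carbon would give a bridgehead alkene, so both are disfavoured.
- The radical has no accessible 1,5-H transfer.

**Step 9**
Reactants: 11
Product: 12, [(1R,2R,5E,7R)-5-methyl-10-methylidene-9-oxo-8-oxabicyclo[5.2.2]undec-5-en-2-yl]acetaldehyde
Conditions: PPTS, acetone/H2O (9:1), 50 °C
Reagents that add atoms: water, O (carbonyl oxygen)
Why: Mild acetal hydrolysis; the bridged lactone is stable, and C11a is a bridgehead so it can neither epimerise nor let the methylidene migrate into conjugation.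

**Step 10**
Reactants: 13, 2-methylbut-3-en-2-ol; 14, (E)-but-2-enal
Product: 15, (2E)-4-hydroxy-4-methylpent-2-enal
Conditions: Hoveyda–Grubbs II (2 mol %), CH2Cl2, 40 °C, excess 14
Reagents that add atoms: none
Why: Cross-metathesis of the hindered tertiary allylic alcohol with an enal gives the E-enal selectively.

**Step 11**
Reactants: 12; 15
Product: 16, (2E,4E)-6-hydroxy-6-methyl-2-[(1R,2S,5E,7R)-5-methyl-10-methylidene-9-oxo-8-oxabicyclo[5.2.2]undec-5-en-2-yl]hepta-2,4-dienal
Conditions: pyrrolidine (20 mol %), PhCO2H (20 mol %), PhMe, 4 Å MS, rt→40 °C, 15 (2 equiv)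
Reagents that add atoms: none
Why: Amine-catalysed cross-aldol condensation: 12 is the only enolisable partner and 15 cannot enolise (no γ-H); dehydration gives the thermodynamic α-substituted enal, with CHO trans to the diene chain, which is exactly the required C4=C12 geometry.

**Step 12**
Reactants: 16
Product: 17, 9-O-deacetylasterolaurin D, (1S,4E,4aS,7E,9R,11aR)-4-[(2E)-4-hydroxy-4-methylpent-2-en-1-ylidene]-7-methyl-11-methylidene-1,3,4,4a,5,6,9,10,11,11a-decahydrocyclonona[c]pyran-1,9-diol
Conditions: DIBAL-H (3.5 equiv), CH2Cl2, −78 °C; Rochelle salt work-up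
Reagents that add atoms: none
Why: DIBAL reduces the dienal 1,2 to the C3 allylic alcohol and the bridged lactone to its lactol; ring–chain tautomerism then moves the hemiacetal from the strained C9–O bridge to the fused pyran (C3–O), freeing C9–OH with C4a, C9 and C11a untouched.

**Step 13**
Reactants: 17
Product: 18, 1,9-di-O-acetate of 17 (anomeric mixture)
Conditions: Ac2O, pyridine, DMAP (cat.), CH2Cl2, 0 °C
Reagents that add atoms: acetic anhydride, CC(=O)OC(C)=O (adds two acetyl groups)
Why: Standard acylation of the secondary C9–OH and the lactol OH; the tertiary allylic alcohol is not acylated under these conditions.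

**Step 14**
Reactants: 18
Product: 19, asterolaurin D
Conditions: H2NNH2·HOAc, DMF, 0 °C→rt
Reagents that add atoms: none
Why: Selective anomeric deacetylation (the acyloxy-acetal is far more labile than the secondary allylic acetate) releases the C1 lactol, which settles to the 1S anomer.

## Compound list

1 | but-3-yn-1-ol | C#CCCO | starting material
2 | (2E)-3-methylpent-2-ene-1,5-diol | OC/C=C(\C)CCO | intermediate
3 | (2E)-5-hydroxy-3-methylpent-2-enal | O=C/C=C(\C)CCO | intermediate
4 | (2E)-5-bromo-3-methylpent-2-enal | O=C/C=C(\C)CCBr | intermediate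
5 | 2,3-dibromoprop-1-ene | C=C(Br)CBr | starting material
6 | (4R,5E)-2,8-dibromo-6-methylocta-1,5-dien-4-ol | C=C(Br)C[C@@H](O)/C=C(\C)CCBr | intermediate
7 | 3,3-dimethoxypropanal | COC(OC)CC=O | starting material
8 | ethyl (2Z)-2-bromo-5,5-dimethoxypent-2-enoate | CCOC(=O)/C(Br)=C/CC(OC)OC | intermediate
9 | ethyl (2E)-2-[(4R,5E)-8-bromo-4-hydroxy-6-methylocta-1,5-dien-2-yl]-5,5-dimethoxypent-2-enoate | CCOC(=O)/C(=C/CC(OC)OC)C(=C)C[C@@H](O)/C=C(\C)CCBr | intermediate
10 | (3E,6R)-6-[(1E)-4-bromo-2-methylbut-1-en-1-yl]-3-(3,3-dimethoxypropylidene)-4-methylideneoxan-2-one | C=C1C[C@@H](OC(=O)/C1=C/CC(OC)OC)/C=C(\C)CCBr | intermediate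
11 | (1R,2R,5E,7R)-2-(2,2-dimethoxyethyl)-5-methyl-10-methylidene-8-oxabicyclo[5.2.2]undec-5-en-9-one | C=C1C[C@@H]2/C=C(\C)CC[C@H](CC(OC)OC)[C@H]1C(=O)O2 | intermediate
12 | [(1R,2R,5E,7R)-5-methyl-10-methylidene-9-oxo-8-oxabicyclo[5.2.2]undec-5-en-2-yl]acetaldehyde | C=C1C[C@@H]2/C=C(\C)CC[C@H](CC=O)[C@H]1C(=O)O2 | intermediate
13 | 2-methylbut-3-en-2-ol | C=CC(C)(C)O | starting material
14 | (E)-but-2-enal | C/C=C/C=O | starting material
15 | (2E)-4-hydroxy-4-methylpent-2-enal | O=C/C=C/C(C)(C)O | intermediate
16 | (2E,4E)-6-hydroxy-6-methyl-2-[(1R,2S,5E,7R)-5-methyl-10-methylidene-9-oxo-8-oxabicyclo[5.2.2]undec-5-en-2-yl]hepta-2,4-dienal | C=C1C[C@@H]2/C=C(\C)CC[C@H](/C(C=O)=C\C=C\C(C)(C)O)[C@H]1C(=O)O2 | intermediate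
17 | 9-O-deacetylasterolaurin D | C=C1C[C@@H](O)/C=C(\C)CC[C@@H]2/C(=C\C=C\C(C)(C)O)CO[C@H](O)[C@@H]12 | intermediate
18 | 1,9-di-O-acetate of 17 (anomeric mixture) | C=C1C[C@@H](OC(C)=O)/C=C(\C)CC[C@@H]2/C(=C\C=C\C(C)(C)O)COC(OC(C)=O)[C@@H]12 | intermediate
19 | asterolaurin D | C=C1C[C@@H](OC(C)=O)/C=C(\C)CC[C@@H]2/C(=C\C=C\C(C)(C)O)CO[C@H](O)[C@@H]12 | target

## Step count and risks

Total steps: 14. Longest linear sequence: 12 (Steps 1–4, 6–9, 11–14).

Steps most likely to fail:

1. **Step 8 (radical closure of the bridged nine-membered ring).** Risks are premature reduction of the C5 radical, strain in the bridged transition state, and E/Z scrambling of the alkylidene by reversible stannyl addition. Fallback: make the same C4a–C5 bond anionically. Convert the bromide of 10 to the phenyl sulfone (PhSO2Na), close the ring by intramolecular Michael addition of the sulfonyl carbanion (KHMDS) onto the alkylidene lactone, then desulfonylate reductively.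

2. **Step 11 (cross-aldol condensation).** Risks are self-condensation of 12 or Michael-type side reactions with 15. Fallback: α-methylenate 12 (Eschenmoser's salt) to the 2-substituted acrolein and attach the side chain by Heck coupling with (E)-4-bromo-2-methylbut-3-en-2-ol, which gives the same thermodynamic (E)-enal.

3. **Steps 6–7 (formation and survival of dienyl lactone 10).** Risks are a sluggish hindered Suzuki coupling, competing oxa-Michael addition of the C9 hydroxyl, and Diels–Alder dimerisation of the s-cis diene. Fallback: build the lactone first by Pd-catalysed coupling of 6 with the Reformatsky reagent of ethyl bromoacetate and lactonisation to the 4-methylidene δ-lactone, then introduce the alkylidene by aldol addition to 7 and E1cB dehydration immediately before the radical step.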